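All runs stem from a simulated flask with constants of no real substance, noise included.

Oak's last reading stands higher than maple's, 80.0 % against 70.3 %, although both flasks carry 0.1 mol% of catalyst, and two chemists read that gap differently before the new flasks are run.

| flask | substrate | reagent | catalyst | temperature | remark | time |
|---|---|---|---|---|---|---|
| cedar | 0.10 M | 0.32 equiv | 0.1 mol% | 45 °C | run made earlier |  |
| oak | 0.10 M | 1.8 equiv | 0.1 mol% | 65 °C | run made earlier |  |
| maple | 0.24 M | 0.95 equiv | 0.1 mol% | 45 °C | run made earlier |  |
| Monday's | 0.10 M | 0.950 equiv | 0.1 mol% | 50 °C |  | 10 h |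
| Thursday's | 0.10 M | 0.640 equiv | 0.1 mol% | 80 °C |  | 10 h |
| Sunday's | 0.10 M | 0.950 equiv | 0.3 mol% | 50 °C |  | 10 h |
| Wednesday's | 0.10 M | 0.950 equiv | 0.4 mol% | 80 °C |  | 10 h |
| Friday's | 0.10 M | 1.40 equiv | 0.1 mol% | 50 °C |  | 10 h |
| Saturday's | 0.30 M | 0.240 equiv | 0.06 mol% | 50 °C |  | 10 h |

| run | time / h | target / % |
|---|---|---|
| cedar | 1.33 | 5.4 |
| cedar | 2.50 | 9.1 |
| cedar | 4.00 | 13.0 |
| cedar | 5.00 | 14.7 |
| cedar | 6.00 | 18.8 |
| cedar | 8.00 | 18.6 |
| oak | 0.250 | 13.3 |
| oak | 0.500 | 25.7 |
| oak | 0.667 | 35.6 |
| oak | 1.33 | 55.8 |
| oak | 2.00 | 67.9 |
| oak | 4.00 | 80.0 |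
| maple | 0.500 | 22.3 |
| maple | 1.00 | 34.5 |
| maple | 2.00 | 49.9 |
| maple | 4.00 | 67.2 |
| maple | 8.00 | 70.3 |

(standard deviation of a reading: 1 percentage point)

- all flasks from highest to lowest amount of target, in percent of the substrate charged, at 10 h (Monday's / Thursday's / Sunday's / Wednesday's / Friday's / Saturday's)
- the same order at 30 min (Monday's / Thursday's / Sunday's / Wednesday's / Friday's / Saturday's)
- the amount of target, in percent of the substrate charged of the flask you put first, at 10 h
- the amount of target, in percent of the substrate charged of the flask you put last, at 10 h

- what was read earlier has a scatter of 1 percentage point, one standard deviation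

The first chemist counts turnovers, as target per catalyst. Maple's last reading gives 703 and oak's 800, and she says: “I read this as catalyst death at about 700–800 turnovers.” On that view a higher loading buys yield, and her forecast is Wednesday's > Sunday's > Friday's > Thursday's > Monday's > Saturday's at the end, with Wednesday's at 93 % and Saturday's at 23.5 %, and Wednesday's > Thursday's > Sunday's > Friday's > Monday's > Saturday's at the early reading.

The second chemist follows one molecule through two forks. At the first, substrate meets reagent and catalyst and becomes target. At the second, the target stays or is lost to something the assay doesn't show. If that loss also runs on catalyst, then at one temperature it counts [catalyst] multiplied by time, whatever the turnovers. He points out that maple at 4.00 h stands at 672 turnovers and gains 3.1 percentage points in the next 4.00 h. Oak at 2.00 h stands at 679 turnovers and gains 12 points in the next 2.00 h, though oak is the warmer flask, at 65 °C against 45 °C.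

So he reads each flask on a catalyst clock: its time multiplied by its [catalyst], divided by maple's [catalyst], which gives the hours maple would need for the same exposure. Maple's readings begin to flatten near 4.00 h. Friday's clock reads 4.17 h, close to that. Sunday's reads 12.5 h and Wednesday's 16.7 h, both further on. The clock leaves temperature out, which is 45 °C in maple, 50 °C in Friday's and 80 °C in Wednesday's. He expects those two past their best and puts Friday's first, with 1.40 equiv of reagent. Both put Saturday's last, because its limiting reagent stands at 0.240 equiv.

The flasks give Friday's > Monday's > Sunday's > Wednesday's > Thursday's > Saturday's at the end, with Friday's at 76.0 % and Saturday's at 18.5 %, and Wednesday's > Sunday's > Thursday's > Friday's > Monday's > Saturday's at the early reading.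

    substrate + reagent + catalyst → target + catalyst, rate k1*[substrate]*[reagent]*[catalyst]/(1 + ([substrate]/sat1)) (0.120 M, k = 550 M⁻² min⁻¹, Ea = 43.0 kJ mol⁻¹)
    target + catalyst ⇌ isomer of the product + catalyst, rate k2*[catalyst]*[target] forward; the back reaction follows from the equilibrium constant (K = 4.70, k = 3.00 M⁻¹ min⁻¹, Ea = 54.0 kJ mol⁻¹, ΔH = −40.0 kJ mol⁻¹)
    (constants at 50 °C)

Wednesday's holds 40.9 % of target against the forecast's 93 %, with 100 % of its catalyst present and 53.6 % of the substrate charged standing as isomer of the product, the thermodynamic side of kinetic against thermodynamic control. At 50 °C the turnover view keeps the short clock: at 4.17 h it gave about 77 % for Friday's, which reads 76.0 %, and about 60 % for Monday's, which reads 59.8 %. Friday's holds 9.79 % of isomer of the product at that reading; the same recipe at 0.25 M reads 10.4 h on the clock and holds 31.6 % of isomer of the product beside 68.4 % of target.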